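**Retrosynthetic overview**
- The last bond made is C2–C1': ring B is attached by rhodium-catalysed asymmetric conjugate arylation of a 6-lavandulyl-5,7-bis(MOM)chromone, which sets C2; acid then removes the three MOM ethers.
- Ring C is closed before that as a chromone through O1–C2, from a 2-hydroxyacetophenone via its enaminone; the acetyl carbon enters by ortho-lithiation, and the only free phenol is the SEM-marked oxygen para to the side chain.
- The lavandulyl chain is joined at C1''–C2'' by an enantioselective, gamma-selective allylboration of a symmetric phloroglucinol aldehyde with (E)-2,6-dimethylhepta-2,5-dienyl pinacol boronate; the benzylic oxygen is then removed.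
- Structural feature used: C2'' carries an isopropenyl group, so it is the gamma carbon of a 2-methylallyl nucleophile; the benzylic C1'' sits on C6 of ring A between O5 and O7 and para to O1, so ring A maps onto C2v-symmetric 2,4,6-trihydroxybenzaldehyde, whose para oxygen becomes O1.
- Ring order: ring A is bought, the side chain is installed, ring C is closed, ring B is attached last.

Key step: step 7

Assumption: the sense of induction of (R)-TRIP in step 7 and of (S)-MeO-F12-BIPHEP in step 16 is assigned by analogy with simple aryl aldehydes and unsubstituted chromone; if a model run shows the opposite sense, the antipodal catalyst is used and nothing else changes.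

Remark: the CIP descriptor of C2'' is R in the carbinol and its xanthate and S from the deoxygenated arene to the target, only because the benzylic carbon falls below isopropenyl in priority once its oxygen is gone; no bond at C2'' is touched.

**Step 1**
Reactants: 1 2,4,6-trihydroxybenzaldehyde
Product: 2 2,6-dihydroxy-4-{[2-(trimethylsilyl)ethoxy]methoxy}benzaldehyde
Conditions: SEMCl (1.0 equiv), iPr2NEt (1.1 equiv), THF, −20 → 0 °C
Reagents that add atoms: 2-(trimethylsilyl)ethoxymethyl chloride, C[Si](C)(C)CCOCCl
Why: Williamson-type O-alkylation in which the 4-OH, the most acidic phenol (para to the formyl group) and the only one not tied up in a hydrogen bond to the carbonyl, should react in preference to the two chelated ortho hydroxyls when one equivalent of SEMCl and a weak amine base are used.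

**Step 2**
Reactants: 2 2,6-dihydroxy-4-{[2-(trimethylsilyl)ethoxy]methoxy}benzaldehyde
Product: 3 2,6-bis(methoxymethoxy)-4-{[2-(trimethylsilyl)ethoxy]methoxy}benzaldehyde
Conditions: NaH (2.5 equiv), MOMCl (2.5 equiv), DMF, 0 °C → rt
Reagents that add atoms: chloromethyl methyl ether, COCCl
Why: Williamson-type acetal formation in which full deprotonation by NaH overcomes the chelation of both ortho phenols, while the SEM ether and the non-enolisable aldehyde are inert.

**Step 3**
Reactants: 4 prenyl bromide (1-bromo-3-methylbut-2-ene); 5 2-methylprop-1-enylmagnesium bromide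
Product: 6 2,6-dimethylhepta-2,5-diene
Conditions: CuI (5 mol%), THF, −20 °C → rt
Reagents that add atoms: none
Why: Copper-catalysed cross-coupling of an alkenyl Grignard reagent with an allylic bromide, in which substitution occurs at the unhindered primary carbon of prenyl bromide (attack at the gamma carbon would build a quaternary centre) and gives the symmetric skipped diene.

**Step 4**
Reactants: 6 2,6-dimethylhepta-2,5-diene
Product: 7 (2E)-2,6-dimethylhepta-2,5-dien-1-ol
Conditions: SeO2 (0.25 equiv), t-BuOOH (1.2 equiv), salicylic acid (cat.), CH2Cl2, 0 °C → rt, stopped at partial conversion with recovery of 6; then NaBH4, MeOH, 0 °C to return any enal to the alcohol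
Reagents that add atoms: tert-butyl hydroperoxide, CC(C)(C)OO
Why: Riley allylic oxidation (ene reaction, then 2,3-sigmatropic shift of the allylseleninic acid) attacks the more substituted end of a trisubstituted alkene and oxidises the methyl group trans to the chain, which gives the (E)-allylic alcohol; the two ends of the diene are identical, so only one mono-oxidation product can form.

**Step 5**
Reactants: 7 (2E)-2,6-dimethylhepta-2,5-dien-1-ol
Product: 9 (2E)-1-chloro-2,6-dimethylhepta-2,5-diene, via allylic mesylate 8 (not isolated)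
Conditions: MsCl, 2,4,6-collidine, LiCl, DMF, 0 °C
Reagents that add atoms: lithium chloride, [Li+].[Cl-]
Why: Mesylation followed by SN2 displacement with chloride at the primary allylic carbon under buffered conditions should keep the (E) geometry and avoid allylic transposition.

**Step 6**
Reactants: 9 (2E)-1-chloro-2,6-dimethylhepta-2,5-diene
Product: 10 2-[(2E)-2,6-dimethylhepta-2,5-dien-1-yl]-4,4,5,5-tetramethyl-1,3,2-dioxaborolane
Conditions: B2pin2 (1.1 equiv), Pd2(dba)3 (2 mol%), THF, 60 °C
Reagents that add atoms: bis(pinacolato)diboron, CC1(C)OB(OC1(C)C)B1OC(C)(C)C(C)(C)O1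
Why: Palladium-catalysed allylic borylation (Miyaura-type) in which oxidative addition to zerovalent palladium gives a π-allyl complex, and transmetalation with B2pin2 followed by reductive elimination at the less hindered CH2 terminus gives the linear allylboronate, the syn π-allyl complex being expected to keep the (E) geometry.

**Step 7**
Reactants: 3 2,6-bis(methoxymethoxy)-4-{[2-(trimethylsilyl)ethoxy]methoxy}benzaldehyde; 10 2-[(2E)-2,6-dimethylhepta-2,5-dien-1-yl]-4,4,5,5-tetramethyl-1,3,2-dioxaborolane
Product: 12 (1R,2R)-1-[2,6-bis(methoxymethoxy)-4-{[2-(trimethylsilyl)ethoxy]methoxy}phenyl]-5-methyl-2-(prop-1-en-2-yl)hex-4-en-1-ol, via pinacol borate ester 11 (not isolated)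
Conditions: 10 (1.5 equiv), (R)-TRIP [(R)-3,3'-bis(2,4,6-triisopropylphenyl)-1,1'-binaphthyl-2,2'-diyl hydrogen phosphate] (10 mol%), 4 Å MS, toluene, −30 °C → rt; aq. NaHCO3 work-up
Reagents that add atoms: none
Why: The phosphoric acid hydrogen-bonds to a boronate oxygen of 10 and so raises the Lewis acidity of boron; boron binds the formyl oxygen of 3 and the allyl unit is transferred through a closed six-membered chair (Zimmerman–Traxler) transition state, so the C1''–C2'' bond forms only at the gamma carbon, the B–CH2 carbon becomes the =CH2 of the isopropenyl group, and the borate 11 is hydrolysed on work-up. The closest known reaction type is the chiral phosphoric acid-catalysed allyl- and crotylboration of aryl aldehydes with pinacol boronates. No ring is closed in this step. The carbinol centre C1'' (R) is set by the catalyst, which exposes the Re face of the aldehyde, and C2'' (R in 12, the centre that survives to the target) follows from it through the chair, in which the (E) geometry of 10 places the prenyl-bearing CH2 pseudo-equatorial and gives the anti adduct. The step needs gamma-regioselectivity (inherent in the cyclic transition state), high enantiofacial selectivity (from the catalyst, with little uncatalysed background expected because the hindered, electron-rich aldehyde barely reacts with a pinacol boronate without acid) and a geometrically pure boronate. The aldehyde is C2v-symmetric and non-enolisable, so neither positional isomers nor aldol side reactions can arise.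

**Step 8**
Reactants: 12 (1R,2R)-1-[2,6-bis(methoxymethoxy)-4-{[2-(trimethylsilyl)ethoxy]methoxy}phenyl]-5-methyl-2-(prop-1-en-2-yl)hex-4-en-1-ol
Product: 14 O-{(1R,2R)-1-[2,6-bis(methoxymethoxy)-4-{[2-(trimethylsilyl)ethoxy]methoxy}phenyl]-5-methyl-2-(prop-1-en-2-yl)hex-4-en-1-yl} S-methyl dithiocarbonate, via sodium xanthate salt 13 (not isolated)
Conditions: NaH, THF, 0 °C; CS2; then MeI, 0 °C → rt; used without prolonged storage
Reagents that add atoms: carbon disulfide, S=C=S; iodomethane, CI
Why: Xanthate formation (first stage of the Barton–McCombie deoxygenation), in which the sodium alkoxide adds to CS2 and the dithiocarbonate salt is S-methylated under basic conditions that leave the acetals and both alkenes untouched.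

**Step 9**
Reactants: 14 O-{(1R,2R)-1-[2,6-bis(methoxymethoxy)-4-{[2-(trimethylsilyl)ethoxy]methoxy}phenyl]-5-methyl-2-(prop-1-en-2-yl)hex-4-en-1-yl} S-methyl dithiocarbonate
Product: 15 1,3-bis(methoxymethoxy)-2-[(2S)-5-methyl-2-(prop-1-en-2-yl)hex-4-en-1-yl]-5-{[2-(trimethylsilyl)ethoxy]methoxy}benzene
Conditions: Bu3SnH (2 equiv), Et3B (0.2 equiv), air, toluene, rt
Reagents that add atoms: none
Why: Barton–McCombie radical deoxygenation, in which the stannyl radical adds to the thiocarbonyl sulfur and the C1''–O bond fragments to a stabilised benzylic radical that has no fast cyclisation path onto either alkene (only 3-exo, 4-exo or 5-endo modes) and is reduced by Bu3SnH, so C2'' and both double bonds are kept and room-temperature initiation avoids thermal xanthate elimination.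

**Step 10**
Reactants: 15 1,3-bis(methoxymethoxy)-2-[(2S)-5-methyl-2-(prop-1-en-2-yl)hex-4-en-1-yl]-5-{[2-(trimethylsilyl)ethoxy]methoxy}benzene
Product: 17 1-[2,4-bis(methoxymethoxy)-3-[(2S)-5-methyl-2-(prop-1-en-2-yl)hex-4-en-1-yl]-6-{[2-(trimethylsilyl)ethoxy]methoxy}phenyl]ethan-1-one, via aryllithium 16 (not isolated)
Conditions: n-BuLi (1.2 equiv), THF, 0 °C, 1 h; N-methoxy-N-methylacetamide, −78 → 0 °C; aq. NH4Cl
Reagents that add atoms: N-methoxy-N-methylacetamide, CC(=O)N(C)OC
Why: Directed ortho-metalation followed by Weinreb ketone synthesis; the only two ring hydrogens are equivalent and each lies between two alkoxymethoxy directing groups (OMOM and OSEM), so lithiation is unambiguous, and the chelated tetrahedral adduct releases the methyl ketone only on work-up.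

**Step 11**
Reactants: 17 1-[2,4-bis(methoxymethoxy)-3-[(2S)-5-methyl-2-(prop-1-en-2-yl)hex-4-en-1-yl]-6-{[2-(trimethylsilyl)ethoxy]methoxy}phenyl]ethan-1-one
Product: 18 1-[6-hydroxy-2,4-bis(methoxymethoxy)-3-[(2S)-5-methyl-2-(prop-1-en-2-yl)hex-4-en-1-yl]phenyl]ethan-1-one
Conditions: Bu4NF (4 equiv), THF/DMPU, 60 °C; aq. NH4Cl
Reagents that add atoms: none
Why: Fluoride-induced fragmentation of the aryl SEM ether (attack at silicon, loss of ethene and formaldehyde) frees only the phenol that was para to the original formyl carbon, because MOM ethers do not respond to fluoride.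

**Step 12**
Reactants: 18 1-[6-hydroxy-2,4-bis(methoxymethoxy)-3-[(2S)-5-methyl-2-(prop-1-en-2-yl)hex-4-en-1-yl]phenyl]ethan-1-one
Product: 19 (2E)-3-(dimethylamino)-1-[6-hydroxy-2,4-bis(methoxymethoxy)-3-[(2S)-5-methyl-2-(prop-1-en-2-yl)hex-4-en-1-yl]phenyl]prop-2-en-1-one
Conditions: DMF dimethyl acetal (3 equiv), toluene, 90 °C
Reagents that add atoms: N,N-dimethylformamide dimethyl acetal, COC(OC)N(C)C
Why: Condensation of the acidic acetyl CH3 with the amide acetal gives the (E)-enaminone and supplies the future C2 of ring C.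

**Step 13**
Reactants: 19 (2E)-3-(dimethylamino)-1-[6-hydroxy-2,4-bis(methoxymethoxy)-3-[(2S)-5-methyl-2-(prop-1-en-2-yl)hex-4-en-1-yl]phenyl]prop-2-en-1-one
Product: 20 5,7-bis(methoxymethoxy)-6-[(2S)-5-methyl-2-(prop-1-en-2-yl)hex-4-en-1-yl]-4H-chromen-4-one
Conditions: AcOH (5 equiv), toluene, 60 °C
Reagents that add atoms: none
Why: Acid-promoted intramolecular oxa-Michael addition of the single free phenol to the enaminone and loss of dimethylamine closes ring C as the chromone (O1–C2 bond); because only the former SEM oxygen is free, the side chain is fixed at C6.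

**Step 14**
Reactants: 21 4-bromo-3-methoxyphenol
Product: 22 1-bromo-2-methoxy-4-(methoxymethoxy)benzene
Conditions: MOMCl, iPr2NEt, CH2Cl2, 0 °C → rt
Reagents that add atoms: chloromethyl methyl ether, COCCl
Why: Williamson-type protection of the phenol as its MOM ether so that it tolerates the organolithium step.

**Step 15**
Reactants: 22 1-bromo-2-methoxy-4-(methoxymethoxy)benzene
Product: 25 [2-methoxy-4-(methoxymethoxy)phenyl]boronic acid, via aryllithium 23 (not isolated), via lithium triisopropoxyborate 24 (not isolated)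
Conditions: n-BuLi, THF, −78 °C; B(OiPr)3, −78 °C → rt; aq. NH4Cl
Reagents that add atoms: triisopropyl borate, CC(C)OB(OC(C)C)OC(C)C; water, O
Why: Bromine–lithium exchange is faster than ortho-deprotonation at −78 °C, the aryllithium is trapped by the borate, and mild hydrolysis of the ate complex gives the boronic acid with the MOM ether intact.

**Step 16**
Reactants: 20 5,7-bis(methoxymethoxy)-6-[(2S)-5-methyl-2-(prop-1-en-2-yl)hex-4-en-1-yl]-4H-chromen-4-one; 25 [2-methoxy-4-(methoxymethoxy)phenyl]boronic acid
Product: 26 (2S)-2-[2-methoxy-4-(methoxymethoxy)phenyl]-5,7-bis(methoxymethoxy)-6-[(2S)-5-methyl-2-(prop-1-en-2-yl)hex-4-en-1-yl]-2,3-dihydro-4H-chromen-4-one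
Conditions: 25 (3 equiv, in portions), [Rh(OH)(cod)]2 (3 mol%), (S)-MeO-F12-BIPHEP [2,2'-bis{bis(3,4,5-trifluorophenyl)phosphino}-6,6'-dimethoxy-1,1'-biphenyl] (7 mol%), toluene/H2O, 40 °C, no added base
Reagents that add atoms: none
Why: Hayashi–Miyaura asymmetric conjugate addition, in which the aryl group passes from boron to rhodium and the aryl–rhodium species inserts the C2=C3 bond of the chromone on the face chosen by the chiral diphosphine, which sets C2 as (S) independently of the remote C2'' centre, while base-free protonolysis of the rhodium enolate limits ring opening to the chalcone.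

**Step 17**
Reactants: 26 (2S)-2-[2-methoxy-4-(methoxymethoxy)phenyl]-5,7-bis(methoxymethoxy)-6-[(2S)-5-methyl-2-(prop-1-en-2-yl)hex-4-en-1-yl]-2,3-dihydro-4H-chromen-4-one
Product: 27 (2S)-5,7-dihydroxy-2-(4-hydroxy-2-methoxyphenyl)-6-[(2S)-5-methyl-2-(prop-1-en-2-yl)hex-4-en-1-yl]-2,3-dihydro-4H-chromen-4-one (CNP0102823.1)
Conditions: 3 M aq. HCl, MeOH/THF, 40 °C, quenched with NaHCO3 as soon as the last MOM ether is gone
Reagents that add atoms: none
Why: Acid-catalysed acetal cleavage (transacetalisation to dimethoxymethane) removes the three MOM groups, and the mild temperature and early quench are chosen to avoid cyclisation of the 5- or 7-OH onto the isopropenyl group and epimerisation at C2.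

**Compound list**
1 | 2,4,6-trihydroxybenzaldehyde | O=Cc1c(O)cc(O)cc1O | starting material
2 | 2,6-dihydroxy-4-{[2-(trimethylsilyl)ethoxy]methoxy}benzaldehyde | O=Cc1c(O)cc(OCOCC[Si](C)(C)C)cc1O | intermediate
3 | 2,6-bis(methoxymethoxy)-4-{[2-(trimethylsilyl)ethoxy]methoxy}benzaldehyde | O=Cc1c(OCOC)cc(OCOCC[Si](C)(C)C)cc1OCOC | intermediate
4 | prenyl bromide (1-bromo-3-methylbut-2-ene) | CC(C)=CCBr | starting material
5 | 2-methylprop-1-enylmagnesium bromide | CC(C)=C[Mg]Br | starting material
6 | 2,6-dimethylhepta-2,5-diene | CC(C)=CCC=C(C)C | intermediate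
7 | (2E)-2,6-dimethylhepta-2,5-dien-1-ol | CC(C)=CC/C=C(\C)CO | intermediate
8 | (2E)-2,6-dimethylhepta-2,5-dien-1-yl methanesulfonate (not isolated) | CC(C)=CC/C=C(\C)COS(C)(=O)=O | intermediate
9 | (2E)-1-chloro-2,6-dimethylhepta-2,5-diene | CC(C)=CC/C=C(\C)CCl | intermediate
10 | 2-[(2E)-2,6-dimethylhepta-2,5-dien-1-yl]-4,4,5,5-tetramethyl-1,3,2-dioxaborolane | CC(C)=CC/C=C(\C)CB1OC(C)(C)C(C)(C)O1 | intermediate
11 | pinacol borate ester of alcohol 12 (not isolated) | C=C(C)[C@@H](CC=C(C)C)[C@@H](OB1OC(C)(C)C(C)(C)O1)c1c(OCOC)cc(OCOCC[Si](C)(C)C)cc1OCOC | intermediate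
12 | (1R,2R)-1-[2,6-bis(methoxymethoxy)-4-{[2-(trimethylsilyl)ethoxy]methoxy}phenyl]-5-methyl-2-(prop-1-en-2-yl)hex-4-en-1-ol | C=C(C)[C@@H](CC=C(C)C)[C@@H](O)c1c(OCOC)cc(OCOCC[Si](C)(C)C)cc1OCOC | intermediate
13 | sodium O-alkyl dithiocarbonate (xanthate salt) of 12 (not isolated) | C=C(C)[C@@H](CC=C(C)C)[C@@H](OC(=S)[S-])c1c(OCOC)cc(OCOCC[Si](C)(C)C)cc1OCOC.[Na+] | intermediate
14 | O-{(1R,2R)-1-[2,6-bis(methoxymethoxy)-4-{[2-(trimethylsilyl)ethoxy]methoxy}phenyl]-5-methyl-2-(prop-1-en-2-yl)hex-4-en-1-yl} S-methyl dithiocarbonate | C=C(C)[C@@H](CC=C(C)C)[C@@H](OC(=S)SC)c1c(OCOC)cc(OCOCC[Si](C)(C)C)cc1OCOC | intermediate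
15 | 1,3-bis(methoxymethoxy)-2-[(2S)-5-methyl-2-(prop-1-en-2-yl)hex-4-en-1-yl]-5-{[2-(trimethylsilyl)ethoxy]methoxy}benzene | C=C(C)[C@@H](CC=C(C)C)Cc1c(OCOC)cc(OCOCC[Si](C)(C)C)cc1OCOC | intermediate
16 | aryllithium from 15, lithiated between OMOM and OSEM (not isolated) | C=C(C)[C@@H](CC=C(C)C)Cc1c(OCOC)cc(OCOCC[Si](C)(C)C)c([Li])c1OCOC | intermediate
17 | 1-[2,4-bis(methoxymethoxy)-3-[(2S)-5-methyl-2-(prop-1-en-2-yl)hex-4-en-1-yl]-6-{[2-(trimethylsilyl)ethoxy]methoxy}phenyl]ethan-1-one | C=C(C)[C@@H](CC=C(C)C)Cc1c(OCOC)cc(OCOCC[Si](C)(C)C)c(C(C)=O)c1OCOC | intermediate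
18 | 1-[6-hydroxy-2,4-bis(methoxymethoxy)-3-[(2S)-5-methyl-2-(prop-1-en-2-yl)hex-4-en-1-yl]phenyl]ethan-1-one | C=C(C)[C@@H](CC=C(C)C)Cc1c(OCOC)cc(O)c(C(C)=O)c1OCOC | intermediate
19 | (2E)-3-(dimethylamino)-1-[6-hydroxy-2,4-bis(methoxymethoxy)-3-[(2S)-5-methyl-2-(prop-1-en-2-yl)hex-4-en-1-yl]phenyl]prop-2-en-1-one | C=C(C)[C@@H](CC=C(C)C)Cc1c(OCOC)cc(O)c(C(=O)/C=C/N(C)C)c1OCOC | intermediate
20 | 5,7-bis(methoxymethoxy)-6-[(2S)-5-methyl-2-(prop-1-en-2-yl)hex-4-en-1-yl]-4H-chromen-4-one | C=C(C)[C@@H](CC=C(C)C)Cc1c(OCOC)cc2occc(=O)c2c1OCOC | intermediate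
21 | 4-bromo-3-methoxyphenol | COc1cc(O)ccc1Br | starting material
22 | 1-bromo-2-methoxy-4-(methoxymethoxy)benzene | COc1cc(OCOC)ccc1Br | intermediate
23 | [2-methoxy-4-(methoxymethoxy)phenyl]lithium (not isolated) | COc1cc(OCOC)ccc1[Li] | intermediate
24 | lithium triisopropoxy[2-methoxy-4-(methoxymethoxy)phenyl]borate (not isolated) | COc1cc(OCOC)ccc1[B-](OC(C)C)(OC(C)C)OC(C)C.[Li+] | intermediate
25 | [2-methoxy-4-(methoxymethoxy)phenyl]boronic acid | COc1cc(OCOC)ccc1B(O)O | intermediate
26 | (2S)-2-[2-methoxy-4-(methoxymethoxy)phenyl]-5,7-bis(methoxymethoxy)-6-[(2S)-5-methyl-2-(prop-1-en-2-yl)hex-4-en-1-yl]-2,3-dihydro-4H-chromen-4-one | C=C(C)[C@@H](CC=C(C)C)Cc1c(OCOC)cc2c(c1OCOC)C(=O)C[C@@H](c1ccc(OCOC)cc1OC)O2 | intermediate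
27 | (2S)-5,7-dihydroxy-2-(4-hydroxy-2-methoxyphenyl)-6-[(2S)-5-methyl-2-(prop-1-en-2-yl)hex-4-en-1-yl]-2,3-dihydro-4H-chromen-4-one (CNP0102823.1) | C=C(C)[C@@H](CC=C(C)C)Cc1c(O)cc2c(c1O)C(=O)C[C@@H](c1ccc(O)cc1OC)O2 | target

**Step count**
Total steps: 17. Longest linear sequence: 13 steps (steps 3–13, 16 and 17, from prenyl bromide and the Grignard reagent).

**Steps most likely to fail**

1. Step 7. The aldehyde carbon is flanked by two ortho acetal ethers and deactivated by three oxygen donors, and the boronate is substituted at both the beta and the gamma carbon. Addition may therefore be slow, and the catalyst may discriminate poorly between the aldehyde faces. Fallback: setting out from 3 and 10, the allylboration is run under achiral Lewis acid catalysis (Sc(OTf)3, CH2Cl2, −78 → −40 °C). This accelerates the same closed transition state without changing its anti outcome and should give the racemic anti alcohol rac-(1R*,2R*)-12 F1. The enantiomers of F1 are then separated by preparative chromatography on a chiral stationary phase. The (1R,2R) enantiomer is compound 12, where the route resumes.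

2. Step 16. Insertion may be slow because the boronic acid carries an ortho methoxy group and the chromone is substituted at C5 and C6. The electron-rich boronic acid may also protodeboronate, and the rhodium enolate may open to the chalcone. Fallback: the classical chalcone route, setting out from 18 and 22. Aryl bromide 22 is lithiated (n-BuLi, THF, −78 °C) and formylated with DMF to give 2-methoxy-4-(methoxymethoxy)benzaldehyde F2. Claisen–Schmidt condensation of 18 with F2 (KOH, EtOH, rt) gives the 2'-hydroxychalcone F3. Oxa-Michael cyclisation of F3 (NaOAc, EtOH, reflux) gives 26 together with its (2R) epimer F4. The two C2 epimers are separated by preparative chromatography on a chiral stationary phase, and F4 is re-equilibrated with base through the chalcone and recycled. The fallback comes back to the route at 26.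

3. Step 8 (with its reduction in step 9). The O-benzylic xanthate sits on a 2,4,6-trioxygenated ring, so it may ionise and rearrange from oxygen to sulfur, or eliminate, before the radical chain can cleave it. Fallback: setting out from 12, the free benzylic alcohol is reduced directly by dissolving metal (Li, NH3/THF, −78 °C, then solid NH4Cl). This cleaves the C1''–O bond by electron transfer through the arene and should leave the isolated alkenes and the acetal ethers untouched. It comes back to the route at 15 and makes no new compound.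

**Further compounds**
F1 | step 7 | racemic anti alcohol rac-(1R*,2R*)-12 (both enantiomers) | C=C(C)[C@@H](CC=C(C)C)[C@@H](O)c1c(OCOC)cc(OCOCC[Si](C)(C)C)cc1OCOC.C=C(C)[C@H](CC=C(C)C)[C@H](O)c1c(OCOC)cc(OCOCC[Si](C)(C)C)cc1OCOC
F2 | step 16 | 2-methoxy-4-(methoxymethoxy)benzaldehyde | COc1cc(OCOC)ccc1C=O
F3 | step 16 | (2E)-1-[6-hydroxy-2,4-bis(methoxymethoxy)-3-[(2S)-5-methyl-2-(prop-1-en-2-yl)hex-4-en-1-yl]phenyl]-3-[2-methoxy-4-(methoxymethoxy)phenyl]prop-2-en-1-one | C=C(C)[C@@H](CC=C(C)C)Cc1c(OCOC)cc(O)c(C(=O)/C=C/c2ccc(OCOC)cc2OC)c1OCOC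
F4 | step 16 | (2R)-2-[2-methoxy-4-(methoxymethoxy)phenyl]-5,7-bis(methoxymethoxy)-6-[(2S)-5-methyl-2-(prop-1-en-2-yl)hex-4-en-1-yl]-2,3-dihydro-4H-chromen-4-one | C=C(C)[C@@H](CC=C(C)C)Cc1c(OCOC)cc2c(c1OCOC)C(=O)C[C@H](c1ccc(OCOC)cc1OC)O2
F0 | step 8 | none | none
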